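The route rests on cutting ring B of the ent-labdane at C6–C7 and C5–C10. O7 and the C20 methyl sit cis-1,4 across ring B (on C7 and C10), so they are read as the O–C(=O) bridge of a 2-pyrone whose diene carbons are C10–C7. An intramolecular Diels–Alder reaction of this pyrone with the terminal alkene C5=C6, tethered through C1–C4, should close rings A and B in one operation and set C5, C7 and C10, keeping the lactone bridge. The precursor is a 3,4,5-trisubstituted 2-pyrone: (3R)-hydroxy-dimethylhexenyl tether at C10, side-chain stub at C9, CO2Me (future C17) at C8. The lactone then becomes C20H3 and O7H.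

Key step: step 6

Remark: the target is taken as the ent-labdane (3R,5S,7R,9S,10R) with a 13Z enoate (C12 cis to CO2Me); labdane numbering C1–C20 is used for all intermediates.

Step 1
Reactants: 1 dimethyl 3-oxopentanedioate; 2 triethyl orthoformate
Product: 4 methyl 4-hydroxy-2-oxo-2H-pyran-5-carboxylate, via ethoxymethylene diester 3 (not isolated)
Conditions: Ac2O, 130 °C; then aq. HCl, rt
Reagents that add atoms: water (O)
Why: Ethoxymethylenation of one active methylene (Claisen-type condensation with the orthoformate) followed by hydrolysis of the enol ether and enol lactonisation onto the distal ester should give the 4-hydroxy-2-pyrone; no stereocentre.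

Step 2
Reactants: 5 N-methoxy-N-methylprop-2-enamide; 6 (3-methylbut-2-en-1-yl)magnesium chloride
Product: 7 4,4-dimethylhexa-1,5-dien-3-one
Conditions: THF, −78 to −20 °C; inverse quench into cold aq. HCl
Reagents that add atoms: none
Why: Weinreb ketone synthesis in which the allylic Grignard reagent adds through its gamma carbon (allylic transposition) and the chelated tetrahedral intermediate releases the vinyl ketone only on acidic quench; no stereocentre.

Step 3
Reactants: 4 methyl 4-hydroxy-2-oxo-2H-pyran-5-carboxylate; 7 4,4-dimethylhexa-1,5-dien-3-one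
Product: 9 methyl 3-(4,4-dimethyl-3-oxohex-5-en-1-yl)-2-oxo-4-(trifluoromethanesulfonyloxy)-2H-pyran-5-carboxylate, via Michael adduct 8 (not isolated)
Conditions: i-Pr2NEt, CH2Cl2, rt; then PhNTf2, rt
Reagents that add atoms: N-phenylbis(trifluoromethanesulfonimide) (O=S(=O)(N(c1ccccc1)S(=O)(=O)C(F)(F)F)C(F)(F)F)
Why: C3 of the 4-hydroxy-2-pyrone (central carbon of a vinylogous 1,3-dicarbonyl) should add to the vinyl ketone (Michael addition) and the ammonium enolate formed is O-sulfonylated in the same flask; no stereocentre.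

Step 4
Reactants: 9 pyrone triflate; 10 (4-bromobut-1-yn-1-yl)trimethylsilane
Product: 12 methyl 3-(4,4-dimethyl-3-oxohex-5-en-1-yl)-2-oxo-4-[4-(trimethylsilyl)but-3-yn-1-yl]-2H-pyran-5-carboxylate, via alkylzinc bromide 11 (not isolated)
Conditions: 10, Zn dust, LiCl, THF, 50 °C; then 9, Pd(PPh3)4 (cat.), THF, rt to 40 °C
Reagents that add atoms: none
Why: Negishi coupling: the electron-poor vinylogous acyl triflate should undergo fast oxidative addition to zerovalent palladium and couple with the primary alkylzinc bromide, to which ketone, esters and silylalkyne are inert; no stereocentre.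

Step 5
Reactants: 12 pyrone ketone
Product: 13 methyl 3-[(3R)-3-hydroxy-4,4-dimethylhex-5-en-1-yl]-2-oxo-4-[4-(trimethylsilyl)but-3-yn-1-yl]-2H-pyran-5-carboxylate
Conditions: (S)-2-methyl-CBS-oxazaborolidine (cat.), catecholborane, toluene, −78 °C
Reagents that add atoms: none
Why: Corey–Bakshi–Shibata reduction: the (S)-oxazaborolidine should distinguish the tertiary-alkyl (large) from the CH2 (small) flank and give the (3R)-carbinol, while catecholborane at low temperature leaves pyrone, ester, alkene and alkyne untouched.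

Step 6
Reactants: 13 hydroxy pyrone triene
Product: 14 bridged lactone (20,7-lactone of the labd-8-ene core; 3R,5R,7R,10S)
Conditions: toluene (0.01 M), BHT, 110–120 °C, sealed tube
Reagents that add atoms: none
Why: Thermal, concerted but asynchronous intramolecular [4+2] cycloaddition in which the electron-poor 2-pyrone (diene C10=C9–C8=C7) adds the unactivated alkene C5=C6 with matched polarity (alkene CH2 to the pyrone carbon beta to the ester); the closest known type is the intramolecular pyrone Diels–Alder reaction that keeps the bridging lactone. Ring B closes as the cyclohexene of a 2-oxabicyclo[2.2.2]octenone by the [4+2] mode, and ring A closes at the same time as the six-membered ring of a type 1 intramolecular Diels–Alder reaction through the four-carbon tether C1–C4 in a chair-like arrangement. C7 and C10 are set together because the lactone bridge holds O7 and C20 on one face of ring B. C5 is set relative to C10 by the exo-tether mode (C4 over the lactone, H5 anti to C20), secured by the C9 substituent acting as a steric directing group: in the endo mode C2 of the tether would clash with C11 (A(1,3)-type strain). The absolute sense comes from the (3R)-carbinol, which should sit equatorial on the forming chair of ring A and so select the diene face; this preference is expected to be modest and the epimeric adduct is a separable diastereomer. The step also needs the adduct to keep CO2, which the moderate temperature and the alkene (not alkyne) dienophile should secure.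

Step 7
Reactants: 14 bridged lactone
Product: 15 bridged lactol triol (C17 as CH2OH; C20 as lactol CH(OH); both lactol epimers)
Conditions: i-Bu2AlH (excess), CH2Cl2, −78 °C; aq. KNaC4H4O6 work-up
Reagents that add atoms: none
Why: Partial reduction: i-Bu2AlH at −78 °C should reduce the conjugated ester by 1,2-addition to the allylic alcohol and stop the lactone at the aluminium hemiacetal (lactol after work-up); the new lactol centre is inconsequential.

Step 8
Reactants: 15 bridged lactol triol
Product: 18 (3R,5S,7R,10R)-15,16-dinorlabd-8-en-13-yne-3,7,17-triol, via tosylhydrazone 16 (not isolated), via silylalkyne triol 17 (not isolated)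
Conditions: TsNHNH2, MeOH, 50 °C; then NaBH4, MeOH, reflux; then K2CO3, MeOH, rt
Reagents that add atoms: none
Why: The lactol opens to the C20 aldehyde, which condenses to the tosylhydrazone; Caglioti reduction (hydride addition, then base-mediated loss of sulfinate and N2 in the basic methanolic medium) should give the C20 methyl and free the C7 hydroxyl, and methanolic base then removes the alkynyl silyl group; no stereocentre changes.

Step 9
Reactants: 18 allylic triol
Product: 21 (3R,5S,7R,9S,10R)-15,16-dinorlabd-8(17)-en-13-yne-3,7-diol, via sulfonylhydrazine 19 (not isolated), via allylic diazene 20 (not isolated)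
Conditions: 2-nitrobenzenesulfonylhydrazide, PPh3, DEAD, THF, −30 °C; then 23 °C
Reagents that add atoms: none
Why: Reductive 1,3-transposition of an allylic alcohol: Mitsunobu displacement of the primary allylic hydroxyl (the two secondary hydroxyls are slower), loss of sulfinic acid to the allylic diazene and its retro-ene (sigmatropic) loss of N2 should move the double bond to C8=C17 and deliver H to C9 on the face opposite the axial C20 methyl, setting 9S with the side chain equatorial.

Step 10
Reactants: 21 terminal alkyne diol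
Product: 22 methyl (3R,5S,7R,9S,10R)-3,7-dihydroxy-16-norlabd-8(17)-en-13-yn-15-oate
Conditions: PdCl2 (cat.), CuCl2, NaOAc, CO (1 atm), MeOH, rt
Reagents that add atoms: carbon monoxide ([C-]#[O+]); methanol (CO)
Why: Oxidative alkoxycarbonylation of a terminal alkyne: the palladium acetylide inserts CO and is methanolysed, CuCl2 reoxidising zerovalent palladium to divalent palladium; free hydroxyls should be tolerated and no stereocentre is touched.

Step 11
Reactants: 22 alkynoate
Product: 23 methyl (3R,5S,7R,9S,10R,13Z)-3,7-dihydroxylabda-8(17),13-dien-15-oate (target)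
Conditions: Me2CuLi (from CuI and MeLi, excess), THF, −78 °C; MeOH then aq. NH4Cl at −78 °C
Reagents that add atoms: lithium dimethylcuprate ([Li+].C[Cu-]C)
Why: syn-Carbocupration (conjugate addition) of the alkynoate at −78 °C and cold protonation of the alkenylcuprate with retention should place the new methyl cis to H, that is the C12 chain cis to CO2Me (13Z); excess cuprate covers the two free hydroxyls.

Compound list
1 | dimethyl 3-oxopentanedioate | COC(=O)CC(=O)CC(=O)OC | starting material
2 | triethyl orthoformate | CCOC(OCC)OCC | starting material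
3 | dimethyl 2-(ethoxymethylidene)-3-oxopentanedioate | CCOC=C(C(=O)OC)C(=O)CC(=O)OC | intermediate
4 | methyl 4-hydroxy-2-oxo-2H-pyran-5-carboxylate | COC(=O)C1=COC(=O)C=C1O | intermediate
5 | N-methoxy-N-methylprop-2-enamide | C=CC(=O)N(C)OC | starting material
6 | (3-methylbut-2-en-1-yl)magnesium chloride | CC(C)=CC[Mg]Cl | starting material
7 | 4,4-dimethylhexa-1,5-dien-3-one | C=CC(=O)C(C)(C)C=C | intermediate
8 | methyl 3-(4,4-dimethyl-3-oxohex-5-en-1-yl)-4-hydroxy-2-oxo-2H-pyran-5-carboxylate | COC(=O)C1=COC(=O)C(CCC(=O)C(C)(C)C=C)=C1O | intermediate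
9 | methyl 3-(4,4-dimethyl-3-oxohex-5-en-1-yl)-2-oxo-4-(trifluoromethanesulfonyloxy)-2H-pyran-5-carboxylate | COC(=O)C1=COC(=O)C(CCC(=O)C(C)(C)C=C)=C1OS(=O)(=O)C(F)(F)F | intermediate
10 | (4-bromobut-1-yn-1-yl)trimethylsilane | C[Si](C)(C)C#CCCBr | starting material
11 | bromo[4-(trimethylsilyl)but-3-yn-1-yl]zinc | C[Si](C)(C)C#CCC[Zn]Br | intermediate
12 | methyl 3-(4,4-dimethyl-3-oxohex-5-en-1-yl)-2-oxo-4-[4-(trimethylsilyl)but-3-yn-1-yl]-2H-pyran-5-carboxylate | COC(=O)C1=COC(=O)C(CCC(=O)C(C)(C)C=C)=C1CCC#C[Si](C)(C)C | intermediate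
13 | methyl 3-[(3R)-3-hydroxy-4,4-dimethylhex-5-en-1-yl]-2-oxo-4-[4-(trimethylsilyl)but-3-yn-1-yl]-2H-pyran-5-carboxylate | COC(=O)C1=COC(=O)C(CC[C@@H](O)C(C)(C)C=C)=C1CCC#C[Si](C)(C)C | intermediate
14 | methyl (3R,5R,7R,10S)-3-hydroxy-14-(trimethylsilyl)-15,16-dinorlabd-8-en-13-yn-17-oate 20,7-lactone (C20 carbonyl bridged to O7; H5 anti to C20) | COC(=O)C1=C(CCC#C[Si](C)(C)C)[C@]23CC[C@@H](O)C(C)(C)[C@H]2C[C@H]1OC3=O | intermediate
15 | 20,7-lactol of the 3,17-diol derived from 14 (C17 as CH2OH; ring stereocentres as in 14; both lactol epimers) | OCC1=C(CCC#C[Si](C)(C)C)[C@]23CC[C@@H](O)C(C)(C)[C@H]2C[C@H]1OC3O | intermediate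
16 | 4-methylbenzenesulfonylhydrazone of 3,7,17-trihydroxy-14-(trimethylsilyl)-15,16-dinorlabd-8-en-13-yn-20-al (ring stereocentres as in 15) | OCC1=C(CCC#C[Si](C)(C)C)[C@]2(C=NNS(=O)(=O)c3ccc(C)cc3)CC[C@@H](O)C(C)(C)[C@H]2C[C@H]1O | intermediate
17 | (3R,5S,7R,10R)-14-(trimethylsilyl)-15,16-dinorlabd-8-en-13-yne-3,7,17-triol | OCC1=C(CCC#C[Si](C)(C)C)[C@]2(C)CC[C@@H](O)C(C)(C)[C@H]2C[C@H]1O | intermediate
18 | (3R,5S,7R,10R)-15,16-dinorlabd-8-en-13-yne-3,7,17-triol | OCC1=C(CCC#C)[C@]2(C)CC[C@@H](O)C(C)(C)[C@H]2C[C@H]1O | intermediate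
19 | 1-[(3R,5S,7R,10R)-3,7-dihydroxy-15,16-dinorlabd-8-en-13-yn-17-yl]-1-(2-nitrobenzenesulfonyl)hydrazine | NN(CC1=C(CCC#C)[C@]2(C)CC[C@@H](O)C(C)(C)[C@H]2C[C@H]1O)S(=O)(=O)c1ccccc1[N+](=O)[O-] | intermediate
20 | (3R,5S,7R,10R)-17-diazenyl-15,16-dinorlabd-8-en-13-yne-3,7-diol | N=NCC1=C(CCC#C)[C@]2(C)CC[C@@H](O)C(C)(C)[C@H]2C[C@H]1O | intermediate
21 | (3R,5S,7R,9S,10R)-15,16-dinorlabd-8(17)-en-13-yne-3,7-diol | C=C1[C@H](O)C[C@@H]2C(C)(C)[C@H](O)CC[C@@]2(C)[C@@H]1CCC#C | intermediate
22 | methyl (3R,5S,7R,9S,10R)-3,7-dihydroxy-16-norlabd-8(17)-en-13-yn-15-oate | C=C1[C@H](O)C[C@@H]2C(C)(C)[C@H](O)CC[C@@]2(C)[C@@H]1CCC#CC(=O)OC | intermediate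
23 | methyl (2Z)-5-[(1S,3R,4aS,6R,8aR)-3,6-dihydroxy-5,5,8a-trimethyl-2-methylidenedecahydronaphthalen-1-yl]-3-methylpent-2-enoate (CNP0284783.1) | C=C1[C@H](O)C[C@@H]2C(C)(C)[C@H](O)CC[C@@]2(C)[C@@H]1CC/C(C)=C\C(=O)OC | target

Total step count: 11. Longest linear sequence: 10 steps (steps 1 and 3–11; step 2 is a one-step branch).

Steps most likely to fail

Step 6. What may go wrong: cycloaddition through the endo-tether mode or on the wrong diene face, thermal loss of CO2 from the bridged lactone at the temperature needed, or acyl transfer from the pyrone to the free C3 hydroxyl. The fallback sets out from 13 and changes the controlling group. Silylation (TBSOTf, 2,6-lutidine, CH2Cl2) should give methyl 3-[(3R)-3-(tert-butyldimethylsilyloxy)-4,4-dimethylhex-5-en-1-yl]-2-oxo-4-[4-(trimethylsilyl)but-3-yn-1-yl]-2H-pyran-5-carboxylate F1. Its larger equatorial group and masked hydroxyl should sharpen the chair preference, exclude acyl transfer and allow longer heating at lower temperature or under 10–15 kbar. The resulting 3-O-silyl bridged lactone F2 is desilylated with HF·pyridine and the route is rejoined at 14.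

Step 8. What may go wrong: fragmentation of the alkyldiazene through a C20 radical that is homoallylic to C8=C9 (3-exo closure and reopening, a vinyl shift with ring enlargement), or Bamford–Stevens-type decomposition of the hydrazone anion. The fallback sets out from 14 and moves the transposition ahead of the deoxygenation. LiAlH4 (THF, 0 °C) should reduce lactone and ester to the 3,7,17,20-tetraol F3. The same Mitsunobu and diazene transposition (the neopentyl C20 hydroxyl cannot be displaced) should pass through the 17-sulfonylhydrazine F4 and the 17-diazene F5 to the 8(17)-ene 3,7,20-triol F6. TEMPO and PhI(OAc)2 then oxidise the primary hydroxyl to the C20 aldehyde F7. Its tosylhydrazone F8 is reduced with NaBH4 in refluxing MeOH, now with no alkene flanking C20, to the C20-methyl silylalkyne F9. Methanolic K2CO3 removes the silyl group and the route is rejoined at 21.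

Step 9. What may go wrong: Mitsunobu activation of the wrong hydroxyl or slow displacement at the hindered allylic carbon, and hydrogen delivery to the wrong face of C9. The fallback sets out from 18. Selective acylation of the primary hydroxyl (ClCO2Me, pyridine, −20 °C) should give the C17 allylic methyl carbonate F10. Formate reduction with Pd(OAc)2, PBu3, HCO2H and Et3N in THF should deliver hydride from the allylpalladium to the more substituted terminus C9, on the face away from the C20 methyl. This gives the exocyclic alkene and rejoins the route at 21.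

Further compounds
F1 | step 6 | methyl 3-[(3R)-3-(tert-butyldimethylsilyloxy)-4,4-dimethylhex-5-en-1-yl]-2-oxo-4-[4-(trimethylsilyl)but-3-yn-1-yl]-2H-pyran-5-carboxylate | COC(=O)C1=COC(=O)C(CC[C@@H](O[Si](C)(C)C(C)(C)C)C(C)(C)C=C)=C1CCC#C[Si](C)(C)C
F2 | step 6 | 3-O-tert-butyldimethylsilyl ether of bridged lactone 14 | COC(=O)C1=C(CCC#C[Si](C)(C)C)[C@]23CC[C@@H](O[Si](C)(C)C(C)(C)C)C(C)(C)[C@H]2C[C@H]1OC3=O
F3 | step 8 | 14-(trimethylsilyl)-15,16-dinorlabd-8-en-13-yne-3,7,17,20-tetraol | OCC1=C(CCC#C[Si](C)(C)C)[C@]2(CO)CC[C@@H](O)C(C)(C)[C@H]2C[C@H]1O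
F4 | step 8 | 1-(2-nitrobenzenesulfonyl)-1-(C17-alkyl)hydrazine of F3 | NN(CC1=C(CCC#C[Si](C)(C)C)[C@]2(CO)CC[C@@H](O)C(C)(C)[C@H]2C[C@H]1O)S(=O)(=O)c1ccccc1[N+](=O)[O-]
F5 | step 8 | 17-diazenyl-14-(trimethylsilyl)-15,16-dinorlabd-8-en-13-yne-3,7,20-triol | N=NCC1=C(CCC#C[Si](C)(C)C)[C@]2(CO)CC[C@@H](O)C(C)(C)[C@H]2C[C@H]1O
F6 | step 8 | 14-(trimethylsilyl)-15,16-dinorlabd-8(17)-en-13-yne-3,7,20-triol | C=C1[C@H](O)C[C@@H]2C(C)(C)[C@H](O)CC[C@@]2(CO)[C@@H]1CCC#C[Si](C)(C)C
F7 | step 8 | 3,7-dihydroxy-14-(trimethylsilyl)-15,16-dinorlabd-8(17)-en-13-yn-20-al | C=C1[C@H](O)C[C@@H]2C(C)(C)[C@H](O)CC[C@@]2(C=O)[C@@H]1CCC#C[Si](C)(C)C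
F8 | step 8 | 4-methylbenzenesulfonylhydrazone of F7 | C=C1[C@H](O)C[C@@H]2C(C)(C)[C@H](O)CC[C@@]2(C=NNS(=O)(=O)c3ccc(C)cc3)[C@@H]1CCC#C[Si](C)(C)C
F9 | step 8 | 14-(trimethylsilyl)-15,16-dinorlabd-8(17)-en-13-yne-3,7-diol | C=C1[C@H](O)C[C@@H]2C(C)(C)[C@H](O)CC[C@@]2(C)[C@@H]1CCC#C[Si](C)(C)C
F10 | step 9 | 17-O-(methoxycarbonyl) derivative of triol 18 | COC(=O)OCC1=C(CCC#C)[C@]2(C)CC[C@@H](O)C(C)(C)[C@H]2C[C@H]1O
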